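The data stem from a simulated flask with made-up constants; noise was put on by code.

This closed, stirred vessel at 25 °C holds one flask, followed so far as the west run, and I want its target at 20 h and the best remedy for the 20 h after that.

- west: starting material 0.10 M; second substrate 0.090 M; free enzyme 0.75 µM; temperature 25 °C; the very flask that is asked about, followed so far
- flask: starting material 0.10 M; second substrate 0.0900 M; free enzyme 0.75 µM; temperature 25 °C; time 20 h

- west (time / h: target / %): 1.00: 51.9; 3.00: 77.7; 6.00: 69.6; 8.00: 63.3; 12.0: 54.9; 15.0: 54.0

(each reading ± 1 percentage point)

- removed target is counted in
- the analysis behind the earlier runs scatters by 1 percentage point, standard deviation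
- steps thought possible: ternary complex -> free enzyme + target; free enzyme -> unfolded enzyme; target + free enzyme <-> isomer of the product + free enzyme; second substrate + starting complex <-> ternary complex; 2 free enzyme <-> resting dimer; starting material + free enzyme <-> starting complex
- additions bring no volume worth counting

- grey: at 20 h take out 90% of the target then present, then wait 20 h
- teal: at 20 h add second substrate, 50.0% of the amount charged, then wait 20 h
- violet: change nothing and wait 20 h more
- green: at 20 h add free enzyme, 100% of the amount charged, then wait 20 h
- ochre: at 20 h raise the temperature by 25 K, then wait 20 h

* target, in percent of the starting material first charged, at 20 h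
* the remedy with the largest gain of target, or "none" below 2 percentage points (grey / teal / violet / green / ochre / none)
* target present, with what was taken out counted in, in percent of the starting material first charged, after teal
* target present, with what was taken out counted in, in percent of the starting material first charged, after ochre

The first rung I can read is the filling of the product pool. The charge of second substrate is smaller than that of starting material, so it is the limiting reagent, and in this flask target plus isomer of the product can reach 90.0% of the starting material charged; at the pace of the first reading, 51.9% in 1.00 h, that takes 1.73 h. The next rung is the settling of target. The excess of c(target) over its last reading, 54.0%, falls from 16 percentage points at 6.00 h to 9.3 points at 8.00 h, which gives, as a reading with its scatter, 2.68 h for the settling half-time, the time in which that excess halves, and this is longer than the filling. The last rung is the time asked, much longer than the settling half-time, so I take the pool in this flask as split, as a reading with its scatter, with a target share of 0.600 and commit to about 54.0% at 20 h. If that share holds, grey has 7.46 half-times to refill and counts 73.4%, so I choose grey; the readings stand at one temperature, so I reckon nothing for ochre.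

The forecast gives 53.5% at 20 h, names grey as best, and puts teal at 59.5% and ochre at 52%, since for ochre “the enzyme dies quickly, and the equilibrium shifts only slightly”.

The flask gives 51.2% at 20 h; the best remedy is grey, with a gain of 19 points, teal ends at 55.6%, and ochre ends at 61.0%, where flask and forecast part by 9 points.

    ternary complex → free enzyme + target (k = 2600 min⁻¹, Ea = 53.0 kJ mol⁻¹)
    free enzyme → unfolded enzyme (k = 3.80 × 10⁻⁴ min⁻¹, Ea = 200 kJ mol⁻¹)
    target + free enzyme ⇌ isomer of the product + free enzyme, rate k3*[free enzyme]*[target] forward; the back reaction follows from the equilibrium constant (K = 0.800, k = 12000 L mol⁻¹ min⁻¹, Ea = 39.0 kJ mol⁻¹, ΔH = −35.0 kJ mol⁻¹)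
    second substrate + starting complex ⇌ ternary complex (K = 14.0 L mol⁻¹, k = 66000 L mol⁻¹ s⁻¹, Ea = 27.0 kJ mol⁻¹, ΔH = −50.0 kJ mol⁻¹)
    2 free enzyme ⇌ resting dimer, settled at all times (K = 2.40 × 10⁶ L mol⁻¹, ΔH = −48.0 kJ mol⁻¹)
    starting material + free enzyme ⇌ starting complex (K = 440 L mol⁻¹, k = 17000 L mol⁻¹ s⁻¹, Ea = 14.0 kJ mol⁻¹, ΔH = 8.00 kJ mol⁻¹)
    (constants at 25 °C)

The slide of target in this flask is its turning into isomer of the product, run by the free enzyme that the undoing of starting complex hands back: without the first this flask holds 90.0% of target at 20 h, without the second 88.4%. Free enzyme in this flask stands at 16.2% of the catalyst charged at 10.0 h and 15.7% at 20.0 h, and the settling half-time puts this flask at 59.5% of target at 10.0 h, where it stands at 58.5%. The neighbour flask with 0.036 M of second substrate holds 3.36% free enzyme at 20 h; scaling the half-time inversely with that share against this flask's at the same time, I reckon 12.5 h, and with the target share kept, 26.3% of target at 20 h; it holds 27.3%.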